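**Plan**
The target is cut first at C2–C4′ and C14–C15′ (guaiane numbering, primes for the half without the carbinol), the two bonds of the central cyclohexene; this gives an alkylidene 2,3-dione guaianolide and dehydrozaluzanin C.
The dione half is then cut at C1–C5. Rings A and B share this bond, flanked by the tetrasubstituted C1=C10 alkene and the trans-fused C6/C7 lactone, which is the imprint of a 4,5-epoxygermacranolide closed across its ten-membered ring, so this half goes back to parthenolide.
Forward: rings A and B form together in the transannular cyclisation; ring A is dehydrated at C4 and oxidised at C3 and C2; dehydrozaluzanin C is made from dehydrocostus lactone; the cyclohexene and the spiro centre are closed last by a vinylogous Michael–aldol union.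
C6, C7 and all primed stereocentres come from the two natural lactones, C5 from anti opening of the epoxide, and C2 and C4′ from the facial preferences of the two halves in the last step.

Key step: step 1

Assumption: alcohols 4, 6 and 9 are drawn as the expected major epimers; each carbinol is oxidised in the following step, so either epimer can be carried on.

**Step 1**
Reactants: 1 parthenolide
Product: 2 micheliolide (4α-hydroxy-5αH-guaia-1(10),11(13)-dien-12,6α-olide)
Conditions: p-toluenesulfonic acid monohydrate (cat.), CH2Cl2, rt
Reagents that add atoms: none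
Why: Protonation of the epoxide oxygen weakens the C5–O bond, and the C1=C10 π bond, held behind C5 in the folded ten-membered ring, attacks C5 with inversion to form the single C1–C5 bond; the tertiary C10 cation then loses H-1 to give the tetrasubstituted C1=C10 alkene. The closest known reaction type is the acid-mediated transannular epoxide–olefin cyclisation of 4,5-epoxygermacranolides to 4-hydroxyguaianolides. Ring A closes 5-exo-trig at the alkene (endo at the epoxide) and ring B closes 7-endo-trig at the alkene (exo at the epoxide), both through the same transannular bond. C5 is set by backside attack anti to the departing oxygen of the trans-epoxide, which places H-5 α; the C4 carbinol keeps its C–O bond and, like C6 and C7, is carried over unchanged from 1. The step needs C1 rather than C10 to bond to C5 and proton loss from C1 rather than from C9 or C14; the crown-like conformation of the E-cyclodecene holds C1 within bonding distance of C5, and the preference for the tetrasubstituted alkene directs the elimination.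

**Step 2**
Reactants: 2 micheliolide
Product: 3 5αH-guaia-1(10),4(15),11(13)-trien-12,6α-olide
Conditions: SOCl2, pyridine, CH2Cl2, −40 → 0 °C
Reagents that add atoms: none
Why: E2 dehydration through the chlorosulfite: H-5 is syn to the α leaving group and cannot be lost, and the freely rotating C15 methyl reaches antiperiplanarity more easily than H-3β of the cyclopentane envelope, so the exocyclic 4(15)-alkene should predominate; no stereocentre is formed.

**Step 3**
Reactants: 3 5αH-guaia-1(10),4(15),11(13)-trien-12,6α-olide
Product: 4 3α-hydroxy-5αH-guaia-1(10),4(15),11(13)-trien-12,6α-olide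
Conditions: SeO2 (0.5 equiv), t-BuOOH, CH2Cl2, 0 °C → rt
Reagents that add atoms: selenium dioxide, O=[Se]=O; tert-butyl hydroperoxide, CC(C)(C)OO
Why: Selenium dioxide allylic oxidation (ene reaction, then [2,3]-sigmatropic shift) of the 1,1-disubstituted 4(15)-alkene hydroxylates the ring methylene C3 and keeps the exocyclic alkene, as is usual for 4(15)-methylene guaianolides; oxygen should enter from the open α-face.

**Step 4**
Reactants: 4 3α-hydroxy-5αH-guaia-1(10),4(15),11(13)-trien-12,6α-olide
Product: 5 3-oxo-5αH-guaia-1(10),4(15),11(13)-trien-12,6α-olide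
Conditions: Dess–Martin periodinane, CH2Cl2, 0 °C → rt
Reagents that add atoms: none
Why: Dess–Martin oxidation of the secondary allylic alcohol gives the exo-methylene ketone under neutral conditions that should leave the deconjugated C1=C10 alkene where it is.

**Step 5**
Reactants: 5 3-oxo-5αH-guaia-1(10),4(15),11(13)-trien-12,6α-olide
Product: 6 2α-hydroxy-3-oxo-5αH-guaia-1(10),4(15),11(13)-trien-12,6α-olide
Conditions: KN(SiMe3)2, THF, −78 °C; then 2-(phenylsulfonyl)-3-phenyloxaziridine, −78 °C; aq. NH4Cl
Reagents that add atoms: 2-(phenylsulfonyl)-3-phenyloxaziridine, O=S(=O)(c1ccccc1)N1OC1c1ccccc1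
Why: Davis α-hydroxylation: the base removes the doubly activated H-2 (α to the C3 ketone, allylic to C1=C10) and the dienolate takes up oxygen at its α-carbon C2, on the α-face anti to C6.

**Step 6**
Reactants: 6 2α-hydroxy-3-oxo-5αH-guaia-1(10),4(15),11(13)-trien-12,6α-olide
Product: 7 2,3-dioxo-5αH-guaia-1(10),4(15),11(13)-trien-12,6α-olide
Conditions: Dess–Martin periodinane, CH2Cl2, 0 °C; short Florisil plug; used at once
Reagents that add atoms: none
Why: Dess–Martin oxidation of the α-ketol gives the 1,2-dione, which has no hydrogen on C1 or C4 and is therefore expected to survive long enough to be used directly.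

**Step 7**
Reactants: 8 dehydrocostus lactone
Product: 9 3-epizaluzanin C (3α-hydroxy-1αH,5αH-guaia-4(15),10(14),11(13)-trien-12,6α-olide)
Conditions: SeO2 (0.5 equiv), t-BuOOH, CH2Cl2, 0 °C → rt
Reagents that add atoms: selenium dioxide, O=[Se]=O; tert-butyl hydroperoxide, CC(C)(C)OO
Why: Selenium dioxide allylic oxidation of the 4(15)-alkene at the cyclopentane methylene C3 is the standard entry to 3-oxygenated dehydrocostus lactone derivatives; oxygen should enter on the convex α-face.

**Step 8**
Reactants: 9 3-epizaluzanin C
Product: 10 dehydrozaluzanin C (3-oxo-1αH,5αH-guaia-4(15),10(14),11(13)-trien-12,6α-olide)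
Conditions: Dess–Martin periodinane, CH2Cl2, 0 °C → rt
Reagents that add atoms: none
Why: Dess–Martin oxidation of the allylic alcohol gives the exocyclic enone without touching the ring-fusion stereocentres.

**Step 9**
Reactants: 7 2,3-dioxo-5αH-guaia-1(10),4(15),11(13)-trien-12,6α-olide; 10 dehydrozaluzanin C
Product: 13 target spiro dimer CNP0269880.2, via triethylammonium dienolate 11 (not isolated), via Michael adduct enolate 12 (not isolated)
Conditions: Et3N (1.2 equiv), 10 (3 equiv), CH2Cl2, −20 °C → rt, slow addition of 7
Reagents that add atoms: none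
Why: Proposed new method: the amine turns the acidic alkylidene 1,2-dione into dienolate 11 (H-14 is γ to the C2 ketone and cis to it across C1=C10), whose unhindered C14 terminus adds to C15′ of the exocyclic enone of 10, and the resulting C4′ enolate 12 closes the cyclohexene by 6-exo-trig aldol addition to the electrophilic C2 ketone, restoring C1=C10; the closest known reaction types are base-mediated vinylogous Michael–aldol annulations (Staunton–Weinreb type, anionic Diels–Alder) and the Diels–Alder union of guaianolide dienones with exocyclic enones; C4′ should bond on the convex α-face of the cis-fused hydroazulenone, anti to C6′, with its flat C3′ carbonyl over ring A and anti to the C2 oxygen in an open, metal-free transition state, and this pairing is possible only on the β-face of C2, which leaves the C2 hydroxyl α as in the target.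

**Compound list**
1 | parthenolide | C[C@@]12CC/C=C(C)/CC[C@H]3C(=C)C(=O)O[C@@H]3[C@H]1O2 | starting material
2 | micheliolide | C[C@@]1(O)CCC2=C(C)CC[C@H]3C(=C)C(=O)O[C@@H]3[C@@H]12 | intermediate
3 | 5αH-guaia-1(10),4(15),11(13)-trien-12,6α-olide | C=C1CCC2=C(C)CC[C@H]3C(=C)C(=O)O[C@@H]3[C@@H]12 | intermediate
4 | 3α-hydroxy-5αH-guaia-1(10),4(15),11(13)-trien-12,6α-olide | C=C1[C@H](O)CC2=C(C)CC[C@H]3C(=C)C(=O)O[C@@H]3[C@@H]12 | intermediate
5 | 3-oxo-5αH-guaia-1(10),4(15),11(13)-trien-12,6α-olide | C=C1C(=O)CC2=C(C)CC[C@H]3C(=C)C(=O)O[C@@H]3[C@@H]12 | intermediate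
6 | 2α-hydroxy-3-oxo-5αH-guaia-1(10),4(15),11(13)-trien-12,6α-olide | C=C1C(=O)[C@H](O)C2=C(C)CC[C@H]3C(=C)C(=O)O[C@@H]3[C@@H]12 | intermediate
7 | 2,3-dioxo-5αH-guaia-1(10),4(15),11(13)-trien-12,6α-olide | C=C1C(=O)C(=O)C2=C(C)CC[C@H]3C(=C)C(=O)O[C@@H]3[C@@H]12 | intermediate
8 | dehydrocostus lactone | C=C1CC[C@H]2C(=C)CC[C@H]3C(=C)C(=O)O[C@@H]3[C@H]21 | starting material
9 | 3-epizaluzanin C | C=C1[C@H](O)C[C@H]2C(=C)CC[C@H]3C(=C)C(=O)O[C@@H]3[C@H]21 | intermediate
10 | dehydrozaluzanin C | C=C1C(=O)C[C@H]2C(=C)CC[C@H]3C(=C)C(=O)O[C@@H]3[C@H]21 | intermediate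
11 | triethylammonium dienolate of 7 (2-oxido-1(2),10(14)-diene) | C=C1C(=O)C([O-])=C2C(=C)CC[C@H]3C(=C)C(=O)O[C@@H]3[C@@H]12.CC[NH+](CC)CC | intermediate
12 | Michael adduct enolate (C14–C15′ bonded, C3′/C4′ enolate, ring A still the 2,3-dione), triethylammonium salt | C=C1C(=O)C(=O)C2=C(CC[C@H]3C(=C)C(=O)O[C@@H]3[C@@H]12)CCC1=C([O-])C[C@H]2C(=C)CC[C@H]3C(=C)C(=O)O[C@@H]3[C@H]21.CC[NH+](CC)CC | intermediate
13 | CNP0269880.2: 2α-hydroxy-3-oxo-guaia-1(10),4(15),11(13)-trien-12,6α-olide joined through C2 (β bond) and C14 to spiro C4′ (bond on its α-face) and C15′ of a 3′-oxo-guaia-10′(14′),11′(13′)-dien-12′,6′α-olide | C=C1C(=O)[C@]2(O)C3=C(CC[C@H]4C(=C)C(=O)O[C@@H]4[C@@H]13)CC[C@]21C(=O)C[C@H]2C(=C)CC[C@H]3C(=C)C(=O)O[C@@H]3[C@H]21 | target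

**Count**
Total steps: 9. Longest linear sequence: 7 (steps 1–6 and 9, from parthenolide).

**Steps most likely to fail**

Step 9 (proposed new method). The risks are poor facial pairing in the ring-closing aldol (attack on the α-face of C2, or a cation-bridged arrangement with the carbonyls syn), addition of the dienolate through oxygen or to a lactone methylene, and self-condensation of the dione before it meets 10. The fallback uses known reaction types and sets out from ketone 5 and enone 10. Soft enolisation of 5 (TBSOTf, Et3N) should give the tert-butyldimethylsilyl dienol ether F1. Saegusa–Ito oxidation with Pd(OAc)2 in MeCN in the presence of 10 should give the cross-conjugated trienone F2, which is trapped at once in a Diels–Alder reaction by the exocyclic enone of 10 to give the 2-deoxy adduct F3. Davis hydroxylation of its C2 enolate (KN(SiMe3)2, then the sulfonyloxaziridine) would then return to the route at 13.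

Step 2. The risks are elimination into the ring toward C3 instead of toward C15, and ionisation of the chlorosulfite. The fallback sets out from 2 and makes use of exactly that ring isomer. Elimination with POCl3 in pyridine should give the 3,4-ene isomer F4. Its trisubstituted alkene should be dihydroxylated on the convex α-face by OsO4 (catalytic) with N-methylmorpholine N-oxide, in preference to the hindered tetrasubstituted and the electron-poor alkenes, to give the 3α,4α-diol F5. Dess–Martin oxidation of the secondary alcohol gives the 4α-hydroxy-3-ketone F6. In F6 the C4 leaving group has no hydrogen on C3 and only a syn hydrogen on C5, so SOCl2 in pyridine can eliminate only toward C15. The route is rejoined at 5, and the selenium oxidation of step 3 is bypassed as well.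

Step 5. The risks are Michael addition of the potassium dienolate to the exocyclic enone or lactone methylene of a second molecule, and oxygen uptake at C10 instead of C2. The fallback avoids any carbanion. Riley oxidation of 5 with SeO2 in wet dioxane at 50 °C should take the doubly activated C2 methylene straight to the dione, so the route is left at 5 and rejoined at 7 without a new compound (F0).

**Further compounds**
F1 | step 9 | 3-(tert-butyldimethylsilyloxy)-5αH-guaia-1(10),2,4(15),11(13)-tetraen-12,6α-olide | C=C1C(O[Si](C)(C)C(C)(C)C)=CC2=C(C)CC[C@H]3C(=C)C(=O)O[C@@H]3[C@@H]12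
F2 | step 9 | 3-oxo-5αH-guaia-1,4(15),10(14),11(13)-tetraen-12,6α-olide | C=C1C(=O)C=C2C(=C)CC[C@H]3C(=C)C(=O)O[C@@H]3[C@@H]12
F3 | step 9 | 2-deoxy adduct (2αH analogue of 13) | C=C1C(=O)[C@@H]2C3=C(CC[C@H]4C(=C)C(=O)O[C@@H]4[C@@H]13)CC[C@]21C(=O)C[C@H]2C(=C)CC[C@H]3C(=C)C(=O)O[C@@H]3[C@H]21
F4 | step 2 | 5αH-guaia-1(10),3,11(13)-trien-12,6α-olide | CC1=CCC2=C(C)CC[C@H]3C(=C)C(=O)O[C@@H]3[C@@H]12
F5 | step 2 | 3α,4α-dihydroxy-5αH-guaia-1(10),11(13)-dien-12,6α-olide | C[C@@]1(O)[C@H](O)CC2=C(C)CC[C@H]3C(=C)C(=O)O[C@@H]3[C@@H]12
F6 | step 2 | 4α-hydroxy-3-oxo-5αH-guaia-1(10),11(13)-dien-12,6α-olide | C[C@@]1(O)C(=O)CC2=C(C)CC[C@H]3C(=C)C(=O)O[C@@H]3[C@@H]12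
F0 | step 5 | none | none
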